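The synthesis rests on cutting the side chain between its second and third carbon counted from pyrrole C5. In 5-vinyl-1H-pyrrole-2-carbaldehyde the second carbon is the terminus of a push-pull π-system that runs through the pyrrole ring to the C2 formyl group, so it accepts a nucleophilic alkyl radical, and the resulting pyrrol-2-ylmethyl radical is delocalised into ring and formyl oxygen. The key step forms this C(sp3)–C(sp3) bond by photoredox decarboxylative Giese-type hydroalkylation: 17-cyanoheptadecanoic acid, activated in situ as its N-hydroxyphthalimide ester, loses CO2 and its 16-cyanohexadecyl radical adds to the vinylpyrrole. The acid derives from commercial octadecanedioic acid mono-tert-butyl ester, the vinylpyrrole from 5-bromopyrrole-2-carbaldehyde.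

Key step: step 5

Remark: the target has no stereocentre and no stereogenic double bond, so it is one achiral compound and no step needs stereocontrol.

Step 1
Reactants: 1 18-(tert-butoxy)-18-oxooctadecanoic acid (octadecanedioic acid mono-tert-butyl ester)
Product: 3 tert-butyl 18-amino-18-oxooctadecanoate, via acyl imidazolide 2 (not isolated)
Conditions: CDI (1.2 equiv), THF, 40 °C, 1 h; then 28% aq. NH3 (excess), 0 °C to rt
Reagents that add atoms: ammonia, N; 1,1'-carbonyldiimidazole, O=C(n1ccnc1)n1ccnc1 (its imidazolyl group is held only by intermediate 2 and none of its atoms remain in 3)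
Why: CDI activation to the acyl imidazolide followed by aminolysis with ammonia (amide formation by acyl substitution) is mild and non-acidic, so the tert-butyl ester at the other chain end should be untouched.

Step 2
Reactants: 3 tert-butyl 18-amino-18-oxooctadecanoate
Product: 4 tert-butyl 17-cyanoheptadecanoate
Conditions: TFAA (1.5 equiv), pyridine (4 equiv), THF, 0 °C to rt
Reagents that add atoms: none
Why: Dehydration of a primary amide with TFAA/pyridine runs through the O-trifluoroacetyl imidate and loss of trifluoroacetate, and the buffered conditions should spare the tert-butyl ester.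

Step 3
Reactants: 4 tert-butyl 17-cyanoheptadecanoate
Product: 5 17-cyanoheptadecanoic acid
Conditions: TFA/CH2Cl2 (1:3), rt
Reagents that add atoms: none
Why: Acidolysis of the tert-butyl ester (alkyl–oxygen cleavage with loss of 2-methylpropene) should free the carboxylic acid, while the nitrile is inert to anhydrous TFA at room temperature.

Step 4
Reactants: 6 5-bromo-1H-pyrrole-2-carbaldehyde
Product: 7 5-ethenyl-1H-pyrrole-2-carbaldehyde
Conditions: vinylboronic acid pinacol ester (1.5 equiv), Pd(dppf)Cl2·CH2Cl2 (5 mol%), K3PO4 (3 equiv), 1,4-dioxane/H2O (4:1), 80 °C; product kept cold with a trace of BHT and used promptly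
Reagents that add atoms: vinylboronic acid pinacol ester (2-ethenyl-4,4,5,5-tetramethyl-1,3,2-dioxaborolane), C=CB1OC(C)(C)C(C)(C)O1
Why: Suzuki–Miyaura coupling: the C5–Br bond is activated towards oxidative addition by the conjugated formyl group, and the N–H should need no protection under phosphate base.

Step 5
Reactants: 5 17-cyanoheptadecanoic acid; 7 5-ethenyl-1H-pyrrole-2-carbaldehyde (2 equiv)
Product: 9 19-(5-formyl-1H-pyrrol-2-yl)nonadecanenitrile (Mycalenitrile 14), via redox-active ester 8 (not isolated)
Conditions: N-hydroxyphthalimide (1.05 equiv), DIC (1.05 equiv), DMAP (5 mol%), CH2Cl2, rt, 2 h; then 7 (2 equiv), Hantzsch ester (1.5 equiv), Ru(bpy)3(PF6)2 (1 mol%), degassed CH2Cl2, blue LEDs (450 nm), rt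
Reagents that add atoms: N-hydroxyphthalimide, O=C1c2ccccc2C(=O)N1O (its atoms are held only by intermediate 8 and leave again as phthalimide; none remain in 9)
Why: Carbodiimide esterification gives the N-(acyloxy)phthalimide 8; Ru(I), formed by reductive quenching of excited Ru(bpy)3 2+ by the Hantzsch ester, transfers one electron to 8, whose radical anion fragments to phthalimide anion, CO2 and the primary 16-cyanohexadecyl radical. This nucleophilic radical adds to the unsubstituted vinyl terminus of 7, and the pyrrol-2-ylmethyl radical so formed, delocalised over the ring and the formyl oxygen, takes a hydrogen atom from the Hantzsch ester (or its radical cation) to give 9. The closest known reaction type is the photoredox decarboxylative Giese reaction (hydroalkylation) of N-(acyloxy)phthalimides with electron-poor alkenes, styrenes and vinyl heteroarenes. No ring is closed and no stereocentre is formed. The step needs attack at the terminal CH2 rather than at ring carbons or the formyl group, which the steric accessibility of that carbon and the stability of the conjugated adduct radical should secure; it also needs hydrogen transfer to outrun oligomerisation of 7, which the excess of the good hydrogen donor and a moderate concentration of 7 favour. The remote nitrile, the pyrrole N–H and the vinylogous-amide aldehyde should be inert to alkyl radicals and to the mild reductant.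

Compound list
1 | 18-(tert-butoxy)-18-oxooctadecanoic acid | CC(C)(C)OC(=O)CCCCCCCCCCCCCCCCC(=O)O | starting material
2 | tert-butyl 18-(1H-imidazol-1-yl)-18-oxooctadecanoate | CC(C)(C)OC(=O)CCCCCCCCCCCCCCCCC(=O)n1ccnc1 | intermediate
3 | tert-butyl 18-amino-18-oxooctadecanoate | CC(C)(C)OC(=O)CCCCCCCCCCCCCCCCC(N)=O | intermediate
4 | tert-butyl 17-cyanoheptadecanoate | CC(C)(C)OC(=O)CCCCCCCCCCCCCCCCC#N | intermediate
5 | 17-cyanoheptadecanoic acid | N#CCCCCCCCCCCCCCCCCC(=O)O | intermediate
6 | 5-bromo-1H-pyrrole-2-carbaldehyde | O=Cc1ccc(Br)[nH]1 | starting material
7 | 5-ethenyl-1H-pyrrole-2-carbaldehyde | C=Cc1ccc(C=O)[nH]1 | intermediate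
8 | 1,3-dioxoisoindolin-2-yl 17-cyanoheptadecanoate | N#CCCCCCCCCCCCCCCCCC(=O)ON1C(=O)c2ccccc2C1=O | intermediate
9 | 19-(5-formyl-1H-pyrrol-2-yl)nonadecanenitrile (Mycalenitrile 14) | N#CCCCCCCCCCCCCCCCCCCc1ccc(C=O)[nH]1 | target

Total step count: 5. Longest linear sequence: 4 steps (steps 1, 2, 3 and 5).

Steps most likely to fail

Step 5. The adduct radical next to the pyrrole may add to further vinylpyrrole (oligomerisation), or the primary radical may be quenched by hydrogen transfer before it adds, so that the coupling does not terminate cleanly by reduction. The fallback changes the termination from reductive to oxidative. It sets out from 5 and 7 and comes back at 9. Acid 5 is converted into ester 8, this time isolated (N-hydroxyphthalimide, DIC, DMAP cat., CH2Cl2, silica plug). Ester 8 is then coupled with 7 in a photoinduced palladium-catalysed decarboxylative Heck reaction (Pd(PPh3)2Cl2, Xantphos, DMA, blue LEDs, rt). There the adduct radical is captured by palladium and β-hydride elimination should give (E)-19-(5-formyl-1H-pyrrol-2-yl)nonadec-18-enenitrile F1. Hydrogenation of the styrene-like alkene (H2 1 atm, 5% Pd/C, EtOAc, rt, stopped after one equivalent of uptake) should then give 9 with nitrile and formyl group intact.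

Step 4. Under aqueous base the pyrrole N–H is deprotonated, the electron-rich pyrrolide may undergo slow oxidative addition and protodebromination, and the vinyl product may polymerise on prolonged heating. The fallback masks the nitrogen and couples without base. It sets out from 6 and comes back at 7. Compound 6 is protected (Boc2O, DMAP cat., MeCN, rt) as tert-butyl 2-bromo-5-formyl-1H-pyrrole-1-carboxylate F2. Stille coupling with tributyl(vinyl)stannane (Pd(PPh3)4, toluene, 80 °C) should give tert-butyl 2-ethenyl-5-formyl-1H-pyrrole-1-carboxylate F3. Methanolysis of the activated N-acylpyrrole carbamate (K2CO3 cat., MeOH, 0 °C) should release 7.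

Step 3. The tert-butyl cation may be captured by the nitrile nitrogen (Ritter-type amide formation after work-up), or cleavage may stall because the long-chain ester dissolves poorly. The fallback inverts the order so that no nitrile is present when the cation is generated. It sets out from 3 and comes back at 5. Amide ester 3 is cleaved first (TFA/CH2Cl2, rt) to 18-amino-18-oxooctadecanoic acid F4. The amide is then dehydrated with TFAA (2.5 equiv)/pyridine in THF, and aqueous NaHCO3 work-up hydrolyses the mixed anhydride of the carboxyl group to give 5.

Further compounds
F1 | step 5 | (E)-19-(5-formyl-1H-pyrrol-2-yl)nonadec-18-enenitrile | N#CCCCCCCCCCCCCCCCC/C=C/c1ccc(C=O)[nH]1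
F2 | step 4 | tert-butyl 2-bromo-5-formyl-1H-pyrrole-1-carboxylate | CC(C)(C)OC(=O)n1c(Br)ccc1C=O
F3 | step 4 | tert-butyl 2-ethenyl-5-formyl-1H-pyrrole-1-carboxylate | CC(C)(C)OC(=O)n1c(C=C)ccc1C=O
F4 | step 3 | 18-amino-18-oxooctadecanoic acid | NC(=O)CCCCCCCCCCCCCCCCC(=O)O
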